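**Plan**

Numbering: ring A is the benzene ring (C4a, C5–C8, C8a), ring B the lactone (C1, O2, C3, C4, C4a, C8a), and the side chain runs C1' to C5' from C3 with the succinate on C4'.
Retrosynthesis: the three benzyl groups (two phenols, the succinic acid) are put back, C3–H/C4–H are removed to give the C3=C4 isocoumarin, and ring B is cut at C4a–C4 and O2–C3. This leaves a gentisic acid unit and a seven-carbon keto sulfoxonium ylide carrying C4, C3 and the esterified side chain.
Enabling feature: ring A is a gentisate (C1 on C8a, oxygen on C8 and C5), so C4a is the only free position ortho to the carboxyl and is exactly where C4 must go; a carboxylate-directed metalation has no other site.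
Forward: ring A is bought as gentisic acid and benzylated; the chain comes from (S)-δ-hexalactone by opening with dimethylsulfoxonium methylide and esterification with monobenzyl succinate; ring B closes in the C–H annulation; hydrogenation of C3=C4 and one hydrogenolysis finish.
Stereochemistry: C4' (S) is carried unchanged from the lactone (chiral pool); C3 (R) is set by the chiral iridium catalyst in the hydrogenation of the enol lactone.

Key step: step 5

Assumption: (S)-δ-hexalactone is taken as purchasable in enantiopure form.
Assumption: the hand of SegPhos is chosen so that it delivers 3R; the sense has to be confirmed in a small screen.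

**Route**

Step 1
Reactants: 1 gentisic acid (2,5-dihydroxybenzoic acid)
Product: 2 benzyl 2,5-bis(benzyloxy)benzoate
Conditions: BnBr (3.5 equiv), K2CO3, DMF, 60 °C
Reagents that add atoms: benzyl bromide, BrCc1ccccc1
Why: Williamson etherification of both phenols and SN2 alkylation of the carboxylate under carbonate base should benzylate all three acidic OH groups in one operation.

Step 2
Reactants: 2 benzyl 2,5-bis(benzyloxy)benzoate
Product: 3 2,5-bis(benzyloxy)benzoic acid
Conditions: NaOH, THF/MeOH/H2O, 60 °C; then 1 M HCl
Reagents that add atoms: sodium hydroxide, [Na+].[OH-]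
Why: Ester saponification (addition–elimination at the acyl carbon) should cleave only the benzyl ester, because aryl benzyl ethers are inert to hydroxide.

Step 3
Reactants: 4 (S)-δ-hexalactone [(6S)-6-methyltetrahydro-2H-pyran-2-one]; 5 trimethylsulfoxonium iodide
Product: 7 (6S)-1-(dimethyloxosulfuranylidene)-6-hydroxyheptan-2-one, via dimethylsulfoxonium methylide 6 (not isolated)
Conditions: 5 (2.5 equiv), KOtBu, THF, reflux; then 4, 0 °C to rt
Reagents that add atoms: none
Why: Acyl substitution of the lactone by the sulfur ylide 6 (the Corey–Chaykovsky reagent acting on an ester) opens the ring, and proton transfer from the acidic α-CH2 of the β-keto sulfoxonium salt gives the stabilised ylide; the carbinol centre is not involved and stays S.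

Step 4
Reactants: 7 (6S)-1-(dimethyloxosulfuranylidene)-6-hydroxyheptan-2-one; 8 monobenzyl succinate [4-(benzyloxy)-4-oxobutanoic acid]
Product: 9 benzyl (2S)-7-(dimethyloxosulfuranylidene)-6-oxoheptan-2-yl succinate
Conditions: DCC, DMAP (10 mol %), CH2Cl2, 0 °C to rt (8 and DCC premixed, then 7 added)
Reagents that add atoms: none
Why: Steglich esterification: the preactivated acid acylates the secondary alcohol with retention (the C–O bond is not broken), while the carbonyl-stabilised sulfoxonium ylide is a poor nucleophile and weak base and should pass through unchanged.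

Step 5
Reactants: 3 2,5-bis(benzyloxy)benzoic acid; 9 benzyl (2S)-7-(dimethyloxosulfuranylidene)-6-oxoheptan-2-yl succinate
Product: 11 benzyl (2S)-5-[5,8-bis(benzyloxy)-1-oxo-1H-isochromen-3-yl]pentan-2-yl succinate, via ring-open keto acid 10 (not isolated)
Conditions: [RuCl2(p-cymene)]2 (5 mol %), NaOAc (0.5 equiv), CF3CH2OH, 80 °C, N2
Reagents that add atoms: none
Why: The divalent ruthenium carboxylate of 3 undergoes acetate-assisted metalation at its only free ortho C–H to give a five-membered ruthenacycle; the ylide carbon of 9 binds, dimethyl sulfoxide leaves to give a ruthenium carbene, migratory insertion of the aryl group forms C4a–C4, and protonation releases keto acid 10. The closest known reaction type is the ruthenium- or rhodium-catalysed carboxylate-directed C–H/O–H annulation of benzoic acids with α-keto sulfoxonium ylides to 3-substituted isocoumarins. Ring B closes when the carboxyl oxygen of 10 adds to the ketone carbon in a 6-exo-trig mode and the resulting hemiketal loses water, forming O2–C3 and the C3=C4 enol lactone. No stereocentre is created, and the C4' centre is remote from every reacting atom and keeps its S configuration. The step needs site selectivity, which is secured because the second ortho position (C8) carries a benzyloxy group, and it needs carbene transfer to carbon to outrun O-alkylation of the acid by the ylide. The electron-rich ring and possible assistance from the neighbouring C5 ether oxygen should help offset the crowding at C4a, and the two ester groups of 9 are spectators.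

Step 6
Reactants: 11 benzyl (2S)-5-[5,8-bis(benzyloxy)-1-oxo-1H-isochromen-3-yl]pentan-2-yl succinate
Product: 12 benzyl (2S)-5-[(3R)-5,8-bis(benzyloxy)-1-oxo-3,4-dihydro-1H-isochromen-3-yl]pentan-2-yl succinate
Conditions: [Ir(cod)Cl]2 (2 mol %), SegPhos (4.4 mol %, using the enantiomer that gives the 3R product), I2 (10 mol %), H2 (50 bar), THF, 40 °C
Reagents that add atoms: none
Why: Iridium–bisphosphine catalysed asymmetric hydrogenation of a cyclic enol ester (isocoumarin to 3,4-dihydroisocoumarin): the chiral ligand on the monovalent iridium precatalyst decides which face of C3=C4 receives hydrogen and so sets C3 as R, the remote C4' centre having no influence, while benzyl ethers and esters are left alone by the homogeneous catalyst.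

Step 7
Reactants: 12 benzyl (2S)-5-[(3R)-5,8-bis(benzyloxy)-1-oxo-3,4-dihydro-1H-isochromen-3-yl]pentan-2-yl succinate
Product: 13 aspergimarin B, 4-{[(2S)-5-[(3R)-5,8-dihydroxy-1-oxo-3,4-dihydro-1H-isochromen-3-yl]pentan-2-yl]oxy}-4-oxobutanoic acid
Conditions: H2 (1 atm), Pd/C (10 wt % palladium on carbon), degassed EtOAc/EtOH, rt
Reagents that add atoms: none
Why: Heterogeneous hydrogenolysis of the two aryl benzyl ethers and the benzyl ester should free both phenols and the carboxylic acid at once; the lactone, the secondary succinate ester and both stereocentres carry no benzylic C–O bond and remain.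

**Compound list**

1 | gentisic acid | O=C(O)c1cc(O)ccc1O | starting material
2 | benzyl 2,5-bis(benzyloxy)benzoate | O=C(OCc1ccccc1)c1cc(OCc2ccccc2)ccc1OCc1ccccc1 | intermediate
3 | 2,5-bis(benzyloxy)benzoic acid | O=C(O)c1cc(OCc2ccccc2)ccc1OCc1ccccc1 | intermediate
4 | (S)-δ-hexalactone | C[C@H]1CCCC(=O)O1 | starting material
5 | trimethylsulfoxonium iodide | C[S+](C)(C)=O.[I-] | starting material
6 | dimethylsulfoxonium methylide | C=S(C)(C)=O | intermediate (not isolated)
7 | (6S)-1-(dimethyloxosulfuranylidene)-6-hydroxyheptan-2-one | C[C@@H](CCCC(=O)C=S(C)(C)=O)O | intermediate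
8 | monobenzyl succinate | O=C(O)CCC(=O)OCc1ccccc1 | starting material
9 | benzyl (2S)-7-(dimethyloxosulfuranylidene)-6-oxoheptan-2-yl succinate | C[C@@H](CCCC(=O)C=S(C)(C)=O)OC(=O)CCC(=O)OCc1ccccc1 | intermediate
10 | 3,6-bis(benzyloxy)-2-[(6S)-6-{[4-(benzyloxy)-4-oxobutanoyl]oxy}-2-oxoheptyl]benzoic acid | C[C@@H](CCCC(=O)Cc1c(OCc2ccccc2)ccc(OCc2ccccc2)c1C(=O)O)OC(=O)CCC(=O)OCc1ccccc1 | intermediate (not isolated)
11 | benzyl (2S)-5-[5,8-bis(benzyloxy)-1-oxo-1H-isochromen-3-yl]pentan-2-yl succinate | C[C@@H](CCCC1=Cc2c(OCc3ccccc3)ccc(OCc3ccccc3)c2C(=O)O1)OC(=O)CCC(=O)OCc1ccccc1 | intermediate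
12 | benzyl (2S)-5-[(3R)-5,8-bis(benzyloxy)-1-oxo-3,4-dihydro-1H-isochromen-3-yl]pentan-2-yl succinate | C[C@@H](CCC[C@@H]1Cc2c(OCc3ccccc3)ccc(OCc3ccccc3)c2C(=O)O1)OC(=O)CCC(=O)OCc1ccccc1 | intermediate
13 | aspergimarin B | C[C@@H](CCC[C@@H]1Cc2c(O)ccc(O)c2C(=O)O1)OC(=O)CCC(=O)O | target

**Count and risks**

Total steps: 7. Longest linear sequence: 5 steps (steps 1, 2, 5, 6, 7 from gentisic acid, or steps 3, 4, 5, 6, 7 from the lactone).

Steps most likely to fail:

1. Step 5. Ruthenation at the crowded C–H between the carboxylate and the C5 benzyloxy group may be slow, so that the ylide is consumed by protonation and O-alkylation of the acid instead of carbene transfer. Fallback: the C4a–C4 bond is made from an aryl iodide, setting out from acid 3, lactone 4 and half-ester 8.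
   - Acid 3 is doubly deprotonated with lithium 2,2,6,6-tetramethylpiperidide (LiTMP, THF, −78 °C); the ring hydrogen flanked by carboxylate and ether oxygen is the most acidic. Quenching with I2 should give 3,6-bis(benzyloxy)-2-iodobenzoic acid F1.
   - Lactone 4 is reduced with iBu2AlH (CH2Cl2, −78 °C) to (6S)-6-methyltetrahydro-2H-pyran-2-ol F2.
   - F2 is homologated with dimethyl (1-diazo-2-oxopropyl)phosphonate, K2CO3, MeOH (Ohira–Bestmann) to (S)-hept-6-yn-2-ol F3.
   - F3 is esterified with 8 (DCC, DMAP) to benzyl (S)-hept-6-yn-2-yl succinate F4.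
   - Coupling of F1 with F4 under Pd(PPh3)4 (zerovalent palladium), ZnCl2, Et3N, DMF, 100 °C (Sonogashira-type coupling followed by 6-endo-dig lactonisation of the alkynyl acid) should give isocoumarin 11, where the route is rejoined.

2. Step 6. The chiral catalyst may discriminate the two faces of the flat, trisubstituted enol-lactone alkene poorly, or take up hydrogen sluggishly. Fallback: catalyst control is given up in favour of separation, setting out from 11.
   - Hydrogenation with the achiral complex [Ir(cod)(PCy3)(py)]PF6 (monovalent iridium), H2, CH2Cl2 keeps the benzyl groups and should give 12 together with its C3 epimer, benzyl (2S)-5-[(3S)-5,8-bis(benzyloxy)-1-oxo-3,4-dihydro-1H-isochromen-3-yl]pentan-2-yl succinate F5.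
   - The two are diastereomers because the side-chain centre is fixed, and would be separated by preparative chromatography on a chiral stationary phase at the cost of half the material; 12 then enters step 7.

3. Step 4. The ylide carbon may be protonated or C-acylated by the activated acid before the alcohol is esterified. Fallback: the succinate is attached after the annulation, setting out from 7.
   - Silylation (TBSCl, imidazole, DMF) gives (6S)-6-[(tert-butyldimethylsilyl)oxy]-1-(dimethyloxosulfuranylidene)heptan-2-one F6.
   - Annulation of F6 with 3 under the step 5 conditions gives 5,8-bis(benzyloxy)-3-[(4S)-4-[(tert-butyldimethylsilyl)oxy]pentyl]-1H-isochromen-1-one F7.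
   - Desilylation with HF·pyridine in THF gives 5,8-bis(benzyloxy)-3-[(4S)-4-hydroxypentyl]-1H-isochromen-1-one F8.
   - Steglich esterification of F8 with 8 (DCC, DMAP, CH2Cl2) returns to 11.

**Further compounds**

F1 | step 5 | 3,6-bis(benzyloxy)-2-iodobenzoic acid | O=C(O)c1c(I)c(OCc2ccccc2)ccc1OCc1ccccc1
F2 | step 5 | (6S)-6-methyltetrahydro-2H-pyran-2-ol (anomer mixture) | C[C@H]1CCCC(O)O1
F3 | step 5 | (S)-hept-6-yn-2-ol | C[C@@H](CCCC#C)O
F4 | step 5 | benzyl (S)-hept-6-yn-2-yl succinate | C[C@@H](CCCC#C)OC(=O)CCC(=O)OCc1ccccc1
F5 | step 6 | benzyl (2S)-5-[(3S)-5,8-bis(benzyloxy)-1-oxo-3,4-dihydro-1H-isochromen-3-yl]pentan-2-yl succinate | C[C@@H](CCC[C@H]1Cc2c(OCc3ccccc3)ccc(OCc3ccccc3)c2C(=O)O1)OC(=O)CCC(=O)OCc1ccccc1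
F6 | step 4 | (6S)-6-[(tert-butyldimethylsilyl)oxy]-1-(dimethyloxosulfuranylidene)heptan-2-one | C[C@@H](CCCC(=O)C=S(C)(C)=O)O[Si](C)(C)C(C)(C)C
F7 | step 4 | 5,8-bis(benzyloxy)-3-[(4S)-4-[(tert-butyldimethylsilyl)oxy]pentyl]-1H-isochromen-1-one | C[C@@H](CCCC1=Cc2c(OCc3ccccc3)ccc(OCc3ccccc3)c2C(=O)O1)O[Si](C)(C)C(C)(C)C
F8 | step 4 | 5,8-bis(benzyloxy)-3-[(4S)-4-hydroxypentyl]-1H-isochromen-1-one | C[C@@H](CCCC1=Cc2c(OCc3ccccc3)ccc(OCc3ccccc3)c2C(=O)O1)O
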